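**Plan**
1. Cuts: the three O‑benzyl groups are cleared and the C4 carbinol is taken back to a ketone. Then O1–C2 and C5–C6 of the oxane ring are cut together (ring atoms: O1, C2 aryl‑bearing, C3, C4, C5, C6 side‑chain‑bearing; C1' is the exocyclic carbinol).
2. Enabling feature: C2 is benzylic and para to the guaiacyl oxygen (latent cation), and C4 carries oxygen (latent C4–C5 enolate). C2–C3–C4–C5 is therefore a 1,4‑zwitterion that can be stored as the strained ring of a 3‑arylcyclobutanone (extra bond C2–C5), and C6=O1 is an aldehyde.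
3. Forward: the four‑membered ring comes from a [2+2] cycloaddition on the styrene made from O‑benzylvanillin, and the aldehyde comes from O‑benzyl‑L‑tyrosine. Lewis acid, strain‑release insertion of the aldehyde C=O into the cyclobutanone then makes the six‑membered ring and joins the heptanoid chain in one step.
4. Stereochemistry: C1' (S) comes from tyrosine by retentive diazotisation, and C6 (S, syn to C1') from chelation control. C2 (R, 2,6‑cis) comes from thermodynamic funnelling through the reversible benzylic C–O bond, and C4 (S, axial OH) from equatorial hydride delivery.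
5. Helpers: the gem‑dichloride (ketene activation) leaves with zinc. The benzyl ethers (donor tuning, chelating ligand) leave by hydrogenolysis at the end.

Key step: step 8

Assumption: intermediates 13 and 14 are titanium‑bound in the flask and are drawn metal‑free as zwitterions. O‑Benzylvanillin and O‑benzyl‑L‑tyrosine are taken as catalogue chemicals.

Step 1
Reactants: 1 4‑(benzyloxy)‑3‑methoxybenzaldehyde (O‑benzylvanillin)
Product: 2 1‑(benzyloxy)‑4‑ethenyl‑2‑methoxybenzene (4‑benzyloxy‑3‑methoxystyrene)
Conditions: Ph3PCH3Br, KOtBu, THF, 0 °C → rt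
Reagents that add atoms: methyltriphenylphosphonium bromide, C[P+](c1ccccc1)(c1ccccc1)c1ccccc1.[Br-]
Why: Wittig methylenation of a non‑enolisable aromatic aldehyde is reliable, leaves the aryl benzyl ether untouched and creates no stereocentre.

Step 2
Reactants: 2 4‑benzyloxy‑3‑methoxystyrene
Product: 3 (±)‑3‑[4‑(benzyloxy)‑3‑methoxyphenyl]‑2,2‑dichlorocyclobutanone
Conditions: Cl3CCOCl, Zn–Cu, Et2O/DME, 0 °C → rt
Reagents that add atoms: trichloroacetyl chloride, ClC(=O)C(Cl)(Cl)Cl
Why: In this ketene–alkene [2+2] cycloaddition the nucleophilic styrene terminus attacks the ketene carbonyl carbon and the CCl2 carbon bonds to the benzylic carbon, which should give the 2,2‑dichloro‑3‑aryl regioisomer as a racemate whose only stereocentre vanishes in step 3.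

Step 3
Reactants: 3 (±)‑3‑[4‑(benzyloxy)‑3‑methoxyphenyl]‑2,2‑dichlorocyclobutanone
Product: 4 3‑[4‑(benzyloxy)‑3‑methoxyphenyl]cyclobutanone (achiral)
Conditions: Zn dust, AcOH, rt
Reagents that add atoms: none
Why: Reductive dechlorination of an α,α‑dichloroketone through zinc enolates is the standard follow‑up to a dichloroketene cycloaddition, spares the ketone and benzyl ether, and leaves a mirror‑symmetric cyclobutanone.

Step 4
Reactants: 5 O‑benzyl‑L‑tyrosine
Product: 8 (S)‑3‑[4‑(benzyloxy)phenyl]‑2‑hydroxypropanoic acid, via diazonium carboxylate 6 (not isolated), via (R)‑α‑lactone 7 (not isolated)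
Conditions: NaNO2, 1 M aq. H2SO4/1,4‑dioxane, 0 °C → rt
Reagents that add atoms: water, O
Why: Diazotisation of an α‑amino acid runs with net retention, because the carboxylate of 6 displaces N2 with inversion to 7 and water opens 7 with a second inversion, so the S centre of tyrosine becomes C1' of the target.

Step 5
Reactants: 8 (S)‑3‑[4‑(benzyloxy)phenyl]‑2‑hydroxypropanoic acid
Product: 9 methyl (S)‑3‑[4‑(benzyloxy)phenyl]‑2‑hydroxypropanoate
Conditions: MeOH, cat. H2SO4, reflux
Reagents that add atoms: methanol, CO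
Why: Fischer esterification touches neither the stereocentre nor the aryl benzyl ether.

Step 6
Reactants: 9 methyl (S)‑3‑[4‑(benzyloxy)phenyl]‑2‑hydroxypropanoate
Product: 10 methyl (S)‑2‑(benzyloxy)‑3‑[4‑(benzyloxy)phenyl]propanoate
Conditions: BnOC(=NH)CCl3, cat. TfOH, CH2Cl2/cyclohexane, 0 °C → rt
Reagents that add atoms: benzyl 2,2,2‑trichloroacetimidate, N=C(OCc1ccccc1)C(Cl)(Cl)Cl
Why: Acid‑catalysed O‑benzylation with the trichloroacetimidate avoids base and hence enolisation of the α‑alkoxy ester, and it installs the ether ligand that the chelate of step 8 needs.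

Step 7
Reactants: 10 methyl (S)‑2‑(benzyloxy)‑3‑[4‑(benzyloxy)phenyl]propanoate
Product: 12 (S)‑2‑(benzyloxy)‑3‑[4‑(benzyloxy)phenyl]propanal, via diisobutylaluminium hemiacetal 11 (not isolated)
Conditions: DIBAL‑H (1.1 equiv), CH2Cl2, −78 °C; then aq. Rochelle salt; used without chromatography
Reagents that add atoms: none
Why: Partial DIBAL‑H reduction of an α‑alkoxy ester stops at −78 °C at the chelate‑stabilised tetrahedral intermediate 11, which releases the aldehyde only on work‑up, and direct use of 12 guards the α‑centre against epimerisation.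

Step 8
Reactants: 4 3‑[4‑(benzyloxy)‑3‑methoxyphenyl]cyclobutanone; 12 (S)‑2‑(benzyloxy)‑3‑[4‑(benzyloxy)phenyl]propanal
Product: 15 (2R,6S)‑2‑[4‑(benzyloxy)‑3‑methoxyphenyl]‑6‑{(1S)‑1‑(benzyloxy)‑2‑[4‑(benzyloxy)phenyl]ethyl}tetrahydro‑4H‑pyran‑4‑one, via enolate/benzylic cation 1,4‑zwitterion 13 (not isolated), via open‑chain aldolate/benzylic cation 14 (not isolated)
Conditions: 12, TiCl4 (1.1 equiv), CH2Cl2, −78 °C; then 4 (1.2 equiv, slow addition) and TiCl4 (1.1 equiv), −78 → −30 °C; sat. aq. NaHCO3
Reagents that add atoms: none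
Why: Proposed new method: TiCl4 on the carbonyl oxygen of 4 should trigger heterolysis of the strained ring bond between the α‑carbon and the aryl‑bearing carbon, because that carbon is benzylic and para to the benzyloxy oxygen, and either of the two enantiotopic bonds gives the same achiral titanium enolate/quinone‑methide‑type cation 13. The enolate CH2 then adds in an open, Mukaiyama‑type aldol to the pre‑formed five‑membered titanium chelate of 12 (C=O and α‑OBn) from the face opposite the CH2Ar group, which sets C6 as S and syn to C1' (Cram chelate control) and gives 14. The titanium alkoxide of 14 closes on the benzylic cation, a 6‑exo‑trig closure when the cation is read as its quinone methide form, so that the aldehyde C=O has been inserted into the four‑membered ring and the ring has grown by two atoms. C2 is set under thermodynamic control, since the new benzylic C2–O1 bond re‑ionises under the Lewis acid and both epimers drain into the chair with aryl group and side chain equatorial (2,6‑cis, 2R). The closest known reaction types are the Lewis acid‑promoted formal [4+2] cycloaddition of 3‑alkoxycyclobutanones with aldehydes and that of 2‑arylcyclobutane‑1,1‑diesters with aldehydes to cis‑2,6‑tetrahydropyrans, and the new element is an aryl group as the only donor on a cyclobutanone. The step needs capture of 13 by the aldehyde to outrun proton transfer to the enone and Friedel–Crafts attack on the arenes, which the chelate‑activated aldehyde, the low temperature and the slow addition of 4 should secure.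

Step 9
Reactants: 15 (2R,6S)‑pyran‑4‑one
Product: 16 (2R,4S,6S)‑2‑[4‑(benzyloxy)‑3‑methoxyphenyl]‑6‑{(1S)‑1‑(benzyloxy)‑2‑[4‑(benzyloxy)phenyl]ethyl}tetrahydro‑2H‑pyran‑4‑ol
Conditions: L‑Selectride, THF, −78 °C; then aq. NaOH, H2O2, 0 °C
Reagents that add atoms: none
Why: In this diastereoselective ketone reduction the bulky trialkylborohydride attacks the 2,6‑diequatorial chair from the equatorial direction, which places the new C4–OH axial (4S, trans to both ring substituents).

Step 10
Reactants: 16 (2R,4S,6S)‑tris(benzyl ether)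
Product: 17 rhoiptelol B, (2R,4S,6S)‑2‑(4‑hydroxy‑3‑methoxyphenyl)‑6‑[(1S)‑1‑hydroxy‑2‑(4‑hydroxyphenyl)ethyl]tetrahydro‑2H‑pyran‑4‑ol
Conditions: H2 (1 atm), 10% Pd/C, EtOAc/EtOH, rt
Reagents that add atoms: none
Why: Catalytic hydrogenolysis should remove the three unhindered O‑benzyl groups faster than it cleaves the secondary, ring‑held C2–O1 bond, and it touches no stereocentre.

**Compound list**
1 | 4‑(benzyloxy)‑3‑methoxybenzaldehyde | COc1cc(C=O)ccc1OCc1ccccc1 | starting material
2 | 4‑benzyloxy‑3‑methoxystyrene | COc1cc(C=C)ccc1OCc1ccccc1 | intermediate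
3 | (±)‑3‑[4‑(benzyloxy)‑3‑methoxyphenyl]‑2,2‑dichlorocyclobutanone | COc1cc(C2CC(=O)C2(Cl)Cl)ccc1OCc1ccccc1 | intermediate
4 | 3‑[4‑(benzyloxy)‑3‑methoxyphenyl]cyclobutanone | COc1cc(C2CC(=O)C2)ccc1OCc1ccccc1 | intermediate
5 | O‑benzyl‑L‑tyrosine | N[C@@H](Cc1ccc(OCc2ccccc2)cc1)C(=O)O | starting material
6 | (S)‑diazonium carboxylate | N#[N+][C@@H](Cc1ccc(OCc2ccccc2)cc1)C(=O)[O-] | intermediate (not isolated)
7 | (R)‑3‑[4‑(benzyloxy)benzyl]oxiran‑2‑one (α‑lactone) | O1[C@H](Cc2ccc(OCc3ccccc3)cc2)C1=O | intermediate (not isolated)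
8 | (S)‑3‑[4‑(benzyloxy)phenyl]‑2‑hydroxypropanoic acid | O[C@@H](Cc1ccc(OCc2ccccc2)cc1)C(=O)O | intermediate
9 | methyl (S)‑3‑[4‑(benzyloxy)phenyl]‑2‑hydroxypropanoate | COC(=O)[C@@H](O)Cc1ccc(OCc2ccccc2)cc1 | intermediate
10 | methyl (S)‑2‑(benzyloxy)‑3‑[4‑(benzyloxy)phenyl]propanoate | COC(=O)[C@@H](OCc1ccccc1)Cc1ccc(OCc2ccccc2)cc1 | intermediate
11 | diisobutylaluminium hemiacetal of 10 (hemiacetal carbon undefined) | COC(O[Al](CC(C)C)CC(C)C)[C@@H](OCc1ccccc1)Cc1ccc(OCc2ccccc2)cc1 | intermediate (not isolated)
12 | (S)‑2‑(benzyloxy)‑3‑[4‑(benzyloxy)phenyl]propanal | O=C[C@@H](OCc1ccccc1)Cc1ccc(OCc2ccccc2)cc1 | intermediate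
13 | 1,4‑zwitterion from 4 (enolate/benzylic cation, Ti‑bound, drawn metal‑free) | C=C([O-])C[CH+]c1ccc(OCc2ccccc2)c(OC)c1 | intermediate (not isolated)
14 | open‑chain (5S,6S)‑aldolate/benzylic cation (Ti‑bound, drawn metal‑free) | COc1cc([CH+]CC(=O)C[C@@H]([C@@H](OCc2ccccc2)Cc2ccc(OCc3ccccc3)cc2)[O-])ccc1OCc1ccccc1 | intermediate (not isolated)
15 | (2R,6S)‑2‑[4‑(benzyloxy)‑3‑methoxyphenyl]‑6‑{(1S)‑1‑(benzyloxy)‑2‑[4‑(benzyloxy)phenyl]ethyl}tetrahydro‑4H‑pyran‑4‑one | COc1cc([C@H]2CC(=O)C[C@@H]([C@@H](OCc3ccccc3)Cc3ccc(OCc4ccccc4)cc3)O2)ccc1OCc1ccccc1 | intermediate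
16 | (2R,4S,6S)‑tris(benzyl ether) of rhoiptelol B | COc1cc([C@H]2C[C@H](O)C[C@@H]([C@@H](OCc3ccccc3)Cc3ccc(OCc4ccccc4)cc3)O2)ccc1OCc1ccccc1 | intermediate
17 | rhoiptelol B | COc1cc([C@H]2C[C@H](O)C[C@@H]([C@@H](O)Cc3ccc(O)cc3)O2)ccc1O | target

**Count:** 10 steps in total. The longest linear sequence is 7 steps (steps 4–10, from 5).

**Steps most likely to fail**

Step 8. The zwitterion may collapse by proton transfer to the open‑chain enone, or alkylate one of the electron‑rich arenes, before the aldehyde is captured. Chelate control may also erode if the ring opens only at a higher temperature. The fallback uses known chemistry and keeps the four‑ to six‑membered ring expansion. It sets out from 12 and comes back at 15.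
- Aldehyde 12 is combined with commercial 3‑ethoxycyclobutanone (CCOC1CC(=O)C1) under SnCl4 or TiCl4 in CH2Cl2 at −78 °C. This is the established alkoxy‑donor version of the formal [4+2] cycloaddition.
- The chelated aldehyde should again react syn and give the 2‑ethoxytetrahydropyran‑4‑one F1, which should lose ethanol in the flask to the 2,3‑dihydro‑4H‑pyran‑4‑one F2.
- Rhodium(I)‑catalysed conjugate addition of (4‑benzyloxy‑3‑methoxyphenyl)boronic acid should deliver the aryl group anti to the side chain and give the 2,6‑trans‑pyranone F3.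
- A catalytic amount of acid (TfOH or BF3·OEt2, CH2Cl2) should equilibrate F3 through the benzylic cation to the 2,6‑cis ketone 15.

Step 2. Zinc chloride may start cationic polymerisation of the electron‑rich styrene. It may also open the donor–acceptor dichlorocyclobutanone as it forms. The fallback sets out from 2 and comes back at 4, bypassing 3 and all zinc salts.
- N,N‑Dimethylacetamide, Tf2O and 2,4,6‑collidine in 1,2‑dichloroethane generate the keteniminium salt.
- Its [2+2] cycloaddition with 2 should give the cyclobutaniminium triflate F4.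
- Aqueous NaHCO3 hydrolyses F4 directly to 4.

Step 10. Hydrogenolysis of the ring benzylic C2–O1 bond may compete while the slow secondary alkyl benzyl ether is being removed. The fallback sets out from 16 and comes back at 17. It replaces surface hydrogenolysis by single‑electron debenzylation with lithium naphthalenide in THF at −78 → −20 °C. The two aryl benzyl ethers should cleave first and leave phenoxides whose rings no longer accept an electron. This shields C2–O1, while the phenyl ring of the remaining alkyl benzyl ether is still reduced. This fallback makes no new compound (F0).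

**Further compounds**
F1 | step 8 | (6S)‑6‑{(1S)‑1‑(benzyloxy)‑2‑[4‑(benzyloxy)phenyl]ethyl}‑2‑ethoxytetrahydro‑4H‑pyran‑4‑one (acetal carbon undefined) | CCOC1CC(=O)C[C@@H]([C@@H](OCc2ccccc2)Cc2ccc(OCc3ccccc3)cc2)O1
F2 | step 8 | (2S)‑2‑{(1S)‑1‑(benzyloxy)‑2‑[4‑(benzyloxy)phenyl]ethyl}‑2,3‑dihydro‑4H‑pyran‑4‑one | O=C1C[C@@H]([C@@H](OCc2ccccc2)Cc2ccc(OCc3ccccc3)cc2)OC=C1
F3 | step 8 | (2S,6S)‑2‑[4‑(benzyloxy)‑3‑methoxyphenyl]‑6‑{(1S)‑1‑(benzyloxy)‑2‑[4‑(benzyloxy)phenyl]ethyl}tetrahydro‑4H‑pyran‑4‑one (2,6‑trans) | COc1cc([C@@H]2CC(=O)C[C@@H]([C@@H](OCc3ccccc3)Cc3ccc(OCc4ccccc4)cc3)O2)ccc1OCc1ccccc1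
F4 | step 2 | N‑{3‑[4‑(benzyloxy)‑3‑methoxyphenyl]cyclobutylidene}‑N‑methylmethanaminium triflate | COc1cc(C2CC(=[N+](C)C)C2)ccc1OCc1ccccc1.[O-]S(=O)(=O)C(F)(F)F
F0 | step 10 | none | none
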